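**Retrosynthetic overview**
1. Arzanol is traced back (fluoride, then acid) to a silyl/MOM-protected form, and the aryl–acetyl bond is cut next: bromination of the one ring CH and Stille coupling with an acetyl equivalent.
2. Key disconnection: the benzene ring is cut at C4–C3, C2–C1 and C4–C5 (C1 = bridge-bearing carbon) into a 3-alkoxy-2-(pyronylmethyl)cyclobutenone, which serves as vinylketene source, and a prenyl-bearing triisopropylsiloxyalkyne.
3. Feature used: the benzene ring has oxygen on C2, C4 and C6, the pyronyl-CH2 on C1 and prenyl on C3 between them, and only C5 (the later acetyl carbon) without a skeletal group. Ketene C=O, ynol-ether oxygen and cyclobutenone enol-ether oxygen deliver exactly this alternation.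
4. The cyclobutenone comes from bis-MOM protection of a methylene-bridged pyrone/cyclobutane-1,3-dione pair (Mannich, then Michael); the pyrone comes from 3-pentanone and malonyl dichloride. The siloxyalkyne comes from Kowalski homologation of ethyl 4-methylpent-3-enoate.
5. Ring order: pyrone ring (step 1), then benzene ring (step 6); the four-membered ring is bought and consumed.

Key step: step 6

Remark: cyclobutane-1,3-dione is taken as a purchased starting material that reacts through its enol (3-hydroxycyclobut-2-en-1-one); enolised compounds are drawn as one tautomer.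

**Step 1**
Reactants: 1 3-pentanone; 2 malonyl dichloride
Product: 3 6-ethyl-4-hydroxy-5-methyl-2H-pyran-2-one
Conditions: neat (excess 1), rt → 50 °C
Reagents that add atoms: none
Why: C-acylation of the ketone enol by the bis-acid chloride followed by enol O-acylation (lactonisation) is the classical malonyl dichloride condensation to 5,6-dialkyl-4-hydroxy-2-pyrones, with the ketone carbon becoming C6 and its α-carbon C5.

**Step 2**
Reactants: 3 6-ethyl-4-hydroxy-5-methyl-2H-pyran-2-one; 4 cyclobutane-1,3-dione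
Product: 7 2-[(6-ethyl-4-hydroxy-5-methyl-2-oxo-2H-pyran-3-yl)methyl]-3-hydroxycyclobut-2-en-1-one, via Mannich base 5 (not isolated), via methylene-pyrandione 6 (not isolated)
Conditions: Me2N=CH2 I (1.0 equiv), MeCN, rt; then 4 (2 equiv), 50 °C; aq. HCl work-up
Reagents that add atoms: N,N-dimethylmethyleneiminium iodide (Eschenmoser's salt), C=[N+](C)C.[I-]
Why: Mannich reaction at the only nucleophilic carbon (C3) of the hydroxypyrone gives 5, which loses dimethylamine to the doubly activated enone 6, and the acidic, fully enolised dione 4 adds to 6 by Michael addition (the standard methylene bridging of two cyclic 1,3-dicarbonyl units); excess 4 should suppress the bis-pyrone and a second alkylation.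

**Step 3**
Reactants: 7 2-[(6-ethyl-4-hydroxy-5-methyl-2-oxo-2H-pyran-3-yl)methyl]-3-hydroxycyclobut-2-en-1-one
Product: 8 2-{[6-ethyl-4-(methoxymethoxy)-5-methyl-2-oxo-2H-pyran-3-yl]methyl}-3-(methoxymethoxy)cyclobut-2-en-1-one
Conditions: MOMCl (2.5 equiv), i-Pr2NEt, CH2Cl2, 0 °C
Reagents that add atoms: chloromethyl methyl ether, COCCl
Why: O-alkylation of both vinylogous acids by the hard electrophile under amine base (Williamson-type acetal formation) should give one cyclobutenone enol ether because the 2-substituted dione is symmetrical, and MOM is chosen on both oxygens because dilute methanolic acid, which a prenylphenol tolerates, removes it at the end.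

**Step 4**
Reactants: 9 4-methylpent-3-enoic acid
Product: 10 ethyl 4-methylpent-3-enoate
Conditions: EtI, K2CO3, DMF, rt
Reagents that add atoms: iodoethane, CCI
Why: SN2 alkylation of the carboxylate under mild base avoids the acid-catalysed lactonisation and double-bond migration that a Fischer esterification of this β,γ-unsaturated acid would invite.

**Step 5**
Reactants: 10 ethyl 4-methylpent-3-enoate
Product: 12 triisopropyl[(5-methylhex-4-en-1-yn-1-yl)oxy]silane, via lithium ynolate 11 (not isolated)
Conditions: CH2Br2, lithium 2,2,6,6-tetramethylpiperidide, THF, −78 °C; n-BuLi, −78 → 0 °C; TIPSCl, −78 → 0 °C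
Reagents that add atoms: dibromomethane, BrCBr; chlorotriisopropylsilane, CC(C)[Si](Cl)(C(C)C)C(C)C
Why: In the Kowalski ester homologation, dibromomethyllithium adds to the ester, bromine–lithium exchange on the dibromoketone enolate triggers the carbenoid 1,2-shift to ynolate 11, and the bulky silyl chloride silylates 11 on oxygen to the siloxyalkyne.

**Step 6**
Reactants: 8 2-{[6-ethyl-4-(methoxymethoxy)-5-methyl-2-oxo-2H-pyran-3-yl]methyl}-3-(methoxymethoxy)cyclobut-2-en-1-one; 12 triisopropyl[(5-methylhex-4-en-1-yn-1-yl)oxy]silane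
Product: 17 6-ethyl-3-{[4-hydroxy-6-(methoxymethoxy)-3-(3-methylbut-2-en-1-yl)-2-(triisopropylsilyloxy)phenyl]methyl}-4-(methoxymethoxy)-5-methyl-2H-pyran-2-one, via vinylketene 13 (not isolated), via 4-vinylcyclobutenone 14 (not isolated), via dienylketene 15 (not isolated), via cyclohexa-2,4-dienone 16 (not isolated)
Conditions: 12 (1.5 equiv), toluene, 80 → 120 °C, sealed tube
Reagents that add atoms: none
Why: On heating, 8 opens by 4π-electrocyclic cleavage of its C1–C4 bond to vinylketene 13, whose electrophilic carbonyl carbon is attacked by the nucleophilic prenyl-bearing carbon of the electron-rich alkyne 12 in a [2+2] cycloaddition that gives 14 (new bonds C4–C3 and C1–C2 of the later arene). A second 4π ring opening of 14 gives dienylketene 15, which closes the benzene ring by 6π-electrocyclisation between the ketene carbon and the terminal CH2 (the C4–C5 bond) to dienone 16, and tautomerisation should deliver phenol 17. This is the Danheiser benzannulation of a cyclobutenone with a trialkylsiloxyalkyne; for the 3-alkoxy substituent the closest analogy is the thermal union of 3-alkoxycyclobutenones with 1-alkoxyalkynes to 3,5-dialkoxyphenols, and as a donor it is expected to raise the ring-opening temperature, hence 120 °C. No stereocentre is formed. The step needs regiocontrol, which the polarity of the ketene–ynol ether addition secures (oxygen-bearing alkyne carbon to the ketene α-carbon), and chemoselectivity, which rests on neutral conditions and on the fully substituted, electron-rich alkoxypyrone being neither a competent diene nor a ketene trap; excess 12 should keep the product phenol from intercepting 13 as an aryl ester.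

**Step 7**
Reactants: 17 6-ethyl-3-{[4-hydroxy-6-(methoxymethoxy)-3-(3-methylbut-2-en-1-yl)-2-(triisopropylsilyloxy)phenyl]methyl}-4-(methoxymethoxy)-5-methyl-2H-pyran-2-one
Product: 18 3-{[5-bromo-4-hydroxy-6-(methoxymethoxy)-3-(3-methylbut-2-en-1-yl)-2-(triisopropylsilyloxy)phenyl]methyl}-6-ethyl-4-(methoxymethoxy)-5-methyl-2H-pyran-2-one
Conditions: NBS (1.0 equiv), CH2Cl2, −78 °C
Reagents that add atoms: N-bromosuccinimide, O=C1CCC(=O)N1Br
Why: Electrophilic aromatic bromination at the single unsubstituted ring carbon, ortho to the free hydroxyl and activated by two further oxygens, should be much faster at −78 °C than bromonium formation at the prenyl alkene, and the pyrone has no free ring position.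

**Step 8**
Reactants: 18 3-{[5-bromo-4-hydroxy-6-(methoxymethoxy)-3-(3-methylbut-2-en-1-yl)-2-(triisopropylsilyloxy)phenyl]methyl}-6-ethyl-4-(methoxymethoxy)-5-methyl-2H-pyran-2-one
Product: 20 3-{[3-acetyl-2,4-dihydroxy-5-(3-methylbut-2-en-1-yl)-6-(triisopropylsilyloxy)phenyl]methyl}-6-ethyl-4-hydroxy-5-methyl-2H-pyran-2-one, via enol ether 19 (not isolated)
Conditions: CH2=C(OEt)SnBu3, Pd(PPh3)4 (cat.), toluene, 100 °C; then 3 M HCl, MeOH, rt → 40 °C
Reagents that add atoms: tributyl(1-ethoxyvinyl)stannane, CCCC[Sn](CCCC)(CCCC)C(=C)OCC; water, O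
Why: Stille coupling installs the masked acetyl group as enol ether 19, and dilute methanolic HCl then hydrolyses the enol ether to the methyl ketone and cleaves both MOM acetals under the conditions customary for MOM-protected prenylphenols, while the hindered aryl silyl ether should persist.

**Step 9**
Reactants: 20 3-{[3-acetyl-2,4-dihydroxy-5-(3-methylbut-2-en-1-yl)-6-(triisopropylsilyloxy)phenyl]methyl}-6-ethyl-4-hydroxy-5-methyl-2H-pyran-2-one
Product: 21 arzanol, 3-{[3-acetyl-2,4,6-trihydroxy-5-(3-methylbut-2-en-1-yl)phenyl]methyl}-6-ethyl-4-hydroxy-5-methyl-2H-pyran-2-one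
Conditions: TBAF, AcOH, THF, 0 °C
Reagents that add atoms: none
Why: Fluoride-mediated cleavage of the aryl silyl ether (desilylation) is fast at 0 °C, and acetic acid buffering should keep the polyphenol from base-induced degradation, leaving prenyl, acetyl and pyrone untouched.

**Compound list**
1 | 3-pentanone | CCC(=O)CC | starting material
2 | malonyl dichloride | O=C(Cl)CC(=O)Cl | starting material
3 | 6-ethyl-4-hydroxy-5-methyl-2H-pyran-2-one | CCc1oc(=O)cc(O)c1C | intermediate
4 | cyclobutane-1,3-dione | O=C1CC(=O)C1 | starting material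
5 | 3-[(dimethylamino)methyl]-6-ethyl-4-hydroxy-5-methyl-2H-pyran-2-one (Mannich base) | CCc1oc(=O)c(CN(C)C)c(O)c1C | intermediate (not isolated)
6 | 6-ethyl-5-methyl-3-methylidene-2H-pyran-2,4(3H)-dione | CCC1=C(C)C(=O)C(=C)C(=O)O1 | intermediate (not isolated)
7 | 2-[(6-ethyl-4-hydroxy-5-methyl-2-oxo-2H-pyran-3-yl)methyl]-3-hydroxycyclobut-2-en-1-one | CCc1oc(=O)c(CC2=C(O)CC2=O)c(O)c1C | intermediate
8 | 2-{[6-ethyl-4-(methoxymethoxy)-5-methyl-2-oxo-2H-pyran-3-yl]methyl}-3-(methoxymethoxy)cyclobut-2-en-1-one | O=C1CC(OCOC)=C1Cc1c(OCOC)c(C)c(CC)oc1=O | intermediate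
9 | 4-methylpent-3-enoic acid | CC(C)=CCC(=O)O | starting material
10 | ethyl 4-methylpent-3-enoate | CCOC(=O)CC=C(C)C | intermediate
11 | lithium 5-methylhex-4-en-1-yn-1-olate | [Li+].[O-]C#CCC=C(C)C | intermediate (not isolated)
12 | triisopropyl[(5-methylhex-4-en-1-yn-1-yl)oxy]silane | CC(C)=CCC#CO[Si](C(C)C)(C(C)C)C(C)C | intermediate
13 | 2-{[6-ethyl-4-(methoxymethoxy)-5-methyl-2-oxo-2H-pyran-3-yl]methyl}-3-(methoxymethoxy)buta-1,3-dien-1-one (vinylketene) | O=C=C(Cc1c(OCOC)c(C)c(CC)oc1=O)C(OCOC)=C | intermediate (not isolated)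
14 | 4-{[6-ethyl-4-(methoxymethoxy)-5-methyl-2-oxo-2H-pyran-3-yl]methyl}-4-[1-(methoxymethoxy)ethenyl]-2-(3-methylbut-2-en-1-yl)-3-(triisopropylsilyloxy)cyclobut-2-en-1-one (racemic) | O=C1C(CC=C(C)C)=C(O[Si](C(C)C)(C(C)C)C(C)C)C1(Cc1c(OCOC)c(C)c(CC)oc1=O)C(OCOC)=C | intermediate (not isolated)
15 | 4-{[6-ethyl-4-(methoxymethoxy)-5-methyl-2-oxo-2H-pyran-3-yl]methyl}-5-(methoxymethoxy)-2-(3-methylbut-2-en-1-yl)-3-(triisopropylsilyloxy)hexa-1,3,5-trien-1-one (ketene and alkoxyvinyl groups cis on the central C=C) | O=C=C(CC=C(C)C)/C(O[Si](C(C)C)(C(C)C)C(C)C)=C(/Cc1c(OCOC)c(C)c(CC)oc1=O)C(OCOC)=C | intermediate (not isolated)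
16 | 4-{[6-ethyl-4-(methoxymethoxy)-5-methyl-2-oxo-2H-pyran-3-yl]methyl}-5-(methoxymethoxy)-2-(3-methylbut-2-en-1-yl)-3-(triisopropylsilyloxy)cyclohexa-2,4-dien-1-one | O=C1CC(OCOC)=C(Cc2c(OCOC)c(C)c(CC)oc2=O)C(O[Si](C(C)C)(C(C)C)C(C)C)=C1CC=C(C)C | intermediate (not isolated)
17 | 6-ethyl-3-{[4-hydroxy-6-(methoxymethoxy)-3-(3-methylbut-2-en-1-yl)-2-(triisopropylsilyloxy)phenyl]methyl}-4-(methoxymethoxy)-5-methyl-2H-pyran-2-one | CCc1oc(=O)c(Cc2c(OCOC)cc(O)c(CC=C(C)C)c2O[Si](C(C)C)(C(C)C)C(C)C)c(OCOC)c1C | intermediate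
18 | 3-{[5-bromo-4-hydroxy-6-(methoxymethoxy)-3-(3-methylbut-2-en-1-yl)-2-(triisopropylsilyloxy)phenyl]methyl}-6-ethyl-4-(methoxymethoxy)-5-methyl-2H-pyran-2-one | CCc1oc(=O)c(Cc2c(OCOC)c(Br)c(O)c(CC=C(C)C)c2O[Si](C(C)C)(C(C)C)C(C)C)c(OCOC)c1C | intermediate
19 | 3-{[5-(1-ethoxyethenyl)-4-hydroxy-6-(methoxymethoxy)-3-(3-methylbut-2-en-1-yl)-2-(triisopropylsilyloxy)phenyl]methyl}-6-ethyl-4-(methoxymethoxy)-5-methyl-2H-pyran-2-one | CCc1oc(=O)c(Cc2c(OCOC)c(C(=C)OCC)c(O)c(CC=C(C)C)c2O[Si](C(C)C)(C(C)C)C(C)C)c(OCOC)c1C | intermediate (not isolated)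
20 | 3-{[3-acetyl-2,4-dihydroxy-5-(3-methylbut-2-en-1-yl)-6-(triisopropylsilyloxy)phenyl]methyl}-6-ethyl-4-hydroxy-5-methyl-2H-pyran-2-one | CCc1oc(=O)c(Cc2c(O)c(C(C)=O)c(O)c(CC=C(C)C)c2O[Si](C(C)C)(C(C)C)C(C)C)c(O)c1C | intermediate
21 | arzanol | CCc1oc(=O)c(Cc2c(O)c(CC=C(C)C)c(O)c(C(C)=O)c2O)c(O)c1C | target

**Totals**
Total steps: 9. Longest linear sequence: 7 (steps 1, 2, 3, 6, 7, 8, 9). The target has no stereocentre.

**Steps most likely to fail**

Step 6. The donor-stabilised cyclobutenone may open too slowly, so that silyl migration in the siloxyalkyne and acylation of the product phenol by the vinylketene outrun the annulation. The fallback gives up ring construction and joins two finished rings at the methylene bridge by known chemistry. It sets out from 3. Commercial 2,4,6-trihydroxyacetophenone is C-prenylated (prenyl bromide, DBU, THF) to 1-[2,4,6-trihydroxy-3-(3-methylbut-2-en-1-yl)phenyl]ethan-1-one F1. Compound 3 is taken through 5 to 6 with Me2N=CH2 I as in step 2, and 6 is trapped by Michael addition of the one free ring carbon of F1. This comes back to the route at 21.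

Step 2. Enone 6 may be captured by a second pyrone enol, or by product 7, faster than by the four-membered enolate, which would lead to symmetrical or doubly alkylated material. The fallback reverses the roles of the two partners. It sets out from 4, which is aminomethylated with Me2N=CH2 I in MeCN to 2-[(dimethylamino)methyl]-3-hydroxycyclobut-2-en-1-one F2, collected as its salt. Warming F2 with 3 releases 2-methylidenecyclobutane-1,3-dione F3, which the pyrone enol, the established Michael donor of this pair, traps at C3. This comes back to the route at 7.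

Step 8. Oxidative addition of zerovalent palladium into a bromide flanked by two oxygen substituents may be slow, so that protodebromination competes with coupling. The fallback builds the acetyl group without a halide or palladium and sets out from 17, bypassing step 7 as well. Magnesium-phenoxide-directed ortho-formylation (MgCl2, Et3N, paraformaldehyde, MeCN, reflux) should give 3-{[5-formyl-4-hydroxy-6-(methoxymethoxy)-3-(3-methylbut-2-en-1-yl)-2-(triisopropylsilyloxy)phenyl]methyl}-6-ethyl-4-(methoxymethoxy)-5-methyl-2H-pyran-2-one F4. MeMgBr (THF, −78 °C) adds to the aldehyde to give the racemic carbinol 6-ethyl-3-{[4-hydroxy-5-(1-hydroxyethyl)-6-(methoxymethoxy)-3-(3-methylbut-2-en-1-yl)-2-(triisopropylsilyloxy)phenyl]methyl}-4-(methoxymethoxy)-5-methyl-2H-pyran-2-one F5. MnO2 in CH2Cl2 oxidises the benzylic alcohol to 3-{[5-acetyl-4-hydroxy-6-(methoxymethoxy)-3-(3-methylbut-2-en-1-yl)-2-(triisopropylsilyloxy)phenyl]methyl}-6-ethyl-4-(methoxymethoxy)-5-methyl-2H-pyran-2-one F6. Treatment with 3 M HCl in MeOH removes both MOM groups and comes back to the route at 20.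

**Further compounds**
F1 | step 6 | 1-[2,4,6-trihydroxy-3-(3-methylbut-2-en-1-yl)phenyl]ethan-1-one | CC(=O)c1c(O)cc(O)c(CC=C(C)C)c1O
F2 | step 2 | 2-[(dimethylamino)methyl]-3-hydroxycyclobut-2-en-1-one | CN(C)CC1=C(O)CC1=O
F3 | step 2 | 2-methylidenecyclobutane-1,3-dione | C=C1C(=O)CC1=O
F4 | step 8 | 3-{[5-formyl-4-hydroxy-6-(methoxymethoxy)-3-(3-methylbut-2-en-1-yl)-2-(triisopropylsilyloxy)phenyl]methyl}-6-ethyl-4-(methoxymethoxy)-5-methyl-2H-pyran-2-one | CCc1oc(=O)c(Cc2c(OCOC)c(C=O)c(O)c(CC=C(C)C)c2O[Si](C(C)C)(C(C)C)C(C)C)c(OCOC)c1C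
F5 | step 8 | 6-ethyl-3-{[4-hydroxy-5-(1-hydroxyethyl)-6-(methoxymethoxy)-3-(3-methylbut-2-en-1-yl)-2-(triisopropylsilyloxy)phenyl]methyl}-4-(methoxymethoxy)-5-methyl-2H-pyran-2-one (racemic) | CCc1oc(=O)c(Cc2c(OCOC)c(C(C)O)c(O)c(CC=C(C)C)c2O[Si](C(C)C)(C(C)C)C(C)C)c(OCOC)c1C
F6 | step 8 | 3-{[5-acetyl-4-hydroxy-6-(methoxymethoxy)-3-(3-methylbut-2-en-1-yl)-2-(triisopropylsilyloxy)phenyl]methyl}-6-ethyl-4-(methoxymethoxy)-5-methyl-2H-pyran-2-one | CCc1oc(=O)c(Cc2c(OCOC)c(C(C)=O)c(O)c(CC=C(C)C)c2O[Si](C(C)C)(C(C)C)C(C)C)c(OCOC)c1C
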